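The grey run, with 4 mM of catalyst, ended at 92.0 % product, and the teal run, with 1 mM, at 45.5 %. I asked whether both lay on one curve.

in all of them: substrate 0.10 M; gas phase 20 mM (held); added ligand 8.3 mM

| run | catalyst | remark | time |
|---|---|---|---|
| teal | 1 mM | run made earlier |  |
| grey | 4 mM | run made earlier |  |
| flask | 2.0 mM |  | 8.0 d |

- teal (time / d: product / %, substrate / %): 2.08: 13.7, 86.1; 4.00: 28.6, 72.7; 6.00: 36.7, 63.3; 8.00: 45.5, 52.3
- grey (time / d: product / %, substrate / %): 1.04: 23.5, 75.7; 3.00: 59.6, 42.2; 5.00: 78.0, 20.8; 8.00: 92.0, 7.3

(scatter of a reading: 1 percentage point)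

- product at 8.0 d, in percent of the substrate charged
- concentration of dissolved gas in solution at 8.0 d, in percent of saturation

- the analysis behind the earlier runs scatters by 1 percentage point, standard deviation
- at the start none of the gas phase is in solution

Of the two reactants, the dissolved gas stands in the smaller amount: a saturated solution holds 20 mM against 0.10 M of substrate, so converting the whole charge takes 5.00 fillings of the solution. The opposite outcome is a gas-starved flask, with a rate set by the crossing and independent of catalyst. I tested this with a pseudo-first-order reckoning, taking ln(1/(1 − y)) divided by catalyst and time, the rate constant per unit of catalyst. Teal gave 0.0759 mM⁻¹ d⁻¹ and grey 0.0789 mM⁻¹ d⁻¹. A rate independent of catalyst would put the grey constant at a quarter of the teal one, but I read a ratio of 1.04. I carried the mean, 0.0774 mM⁻¹ d⁻¹. With the substrate at its full charge, my constant puts the gas demand of the grey run at 31.0 mM d⁻¹ and that of this flask at 15.5 mM d⁻¹, half as much. The grey readings showed no cap at the higher demand, so I expected 71.0 % product in this flask. For the dissolved gas, the readings gave me no figure.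

The forecast said 71 % and 96 %, holding that “transfer outpaces consumption”. The flask gave 70.6 % and 85.2 %, and its product corresponds to a constant of 0.0765 mM⁻¹ d⁻¹.

    gas phase ⇌ dissolved gas, rate k1*(csat - [dissolved gas]) (kL = 0.00570 min⁻¹)
    substrate + dissolved gas + catalyst → catalyst + product (k = 5.40 M⁻² min⁻¹)
    dissolved gas → decomposed reagent (k = 8.00 × 10⁻⁴ min⁻¹)
    catalyst + added ligand ⇌ idle complex (K = 88.0 M⁻¹, k = 1.20 M⁻¹ min⁻¹)
    2 substrate → homo dimer (k = 1.60 × 10⁻⁶ M⁻¹ min⁻¹)

At 8.00 d, dissolved gas in this flask stood at 0.0170 M, made and used at a ratio of 1.00, and it went 4.2 times faster into decomposed reagent than into product. By then this flask held 0.151 M of decomposed reagent, more than the 0.10 M of substrate charged. Read at 3.0 d, the same flask should hold 37.1 % product by my constant, and the computed value is 35.7 %.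

(The numbers in the tables are calculated for substances that don't exist; noise was put on by code.)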